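**Plan**

1. Numbering used throughout: C1 (CH on furan C16), C2 (CH2), C3=C4 (C4 bears the lactone carbonyl C18), C5 (quaternary, bears OCH2 = C19), C6 (CH2), C7 (CHOAc), C8 (=C17H2), C9 (quaternary, CH3 = C20), C10 (CH shared by three rings), C11 (CH2), C12 (C=O on furan C13). Ring A = cyclohexene C1–C5/C10, ring B = cyclohexane C5–C10, ring C = cycloheptenone, ring D = furan, ring E = lactone.
2. Enabling feature: ring A is a cyclohexene whose C3=C4 bond is conjugated with C18=O, a Diels–Alder retron with diene C2=C3–C4=C5 (a 3-vinylbutenolide, ring E) and dienophile C1=C10 (the ring C alkene). The four carbons C6–C9 of ring B are exactly the tether between C5 and C10, so cutting C5–C10 and C1–C2 together opens rings B and A at once.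
3. Further cuts: C4=C5 (aldol condensation of an α-acyloxy ketone), O–C19 (carboxylate alkylation), C6–C7 (Mukaiyama aldol), C8=C17 (α-methylenation), C1=C10 (ring-closing metathesis), C12–C13 (aryllithium on an amide), C9–C11 (Eschenmoser–Claisen rearrangement).
4. Forward order: acyclic chain carrying C9, then ring C onto the purchased furan D, then the side chain C8–C5/C19. In one flask lactone E is closed and then rings A and B by intramolecular [4+2]; the C5–C10 bond closes ring B and completes the skeleton. Silyl-to-acetyl exchange at O7 ends the route.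
5. Stereochemistry: C9 by 1,3-chirality transfer from a Sharpless-resolved (R)-allylic alcohol; C7 by a catalyst-controlled aldol; C1, C5 and C10 all in the cycloaddition, relayed from C9 through the tether and the fixed alkene geometries.

Key step: step 14

Remark: in step 11 the antipode of the chiral catalyst is the one that gives the (S)-carbinol; this is the only stereocentre in the route not fixed by a substrate-based model.

**Route**

Step 1
Reactants: 1 tert-butyl(but-3-yn-1-yloxy)dimethylsilane
Product: 3 rac-(E)-6-(tert-butyldimethylsilyloxy)-4-methylhex-3-en-2-ol, via alkenylalane 2 (not isolated)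
Conditions: Me3Al, Cp2ZrCl2 (0.2 equiv), CH2Cl2, 0 °C to rt; then n-BuLi, THF, −78 °C; CH3CHO, −78 °C to rt; aq. potassium sodium tartrate
Reagents that add atoms: trimethylaluminium C[Al](C)C; acetaldehyde CC=O
Why: Zirconium-catalysed syn-carboalumination (Negishi carboalumination) puts CH3 on the internal and aluminium on the terminal alkyne carbon, which fixes the (E)-trisubstituted alkene, and the derived alkenylaluminate transfers its alkenyl group to acetaldehyde with retention of geometry; the carbinol is racemic at this point.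

Step 2
Reactants: 3 rac-(E)-6-(tert-butyldimethylsilyloxy)-4-methylhex-3-en-2-ol
Product: 4 (2R,3E)-6-(tert-butyldimethylsilyloxy)-4-methylhex-3-en-2-ol
Conditions: Ti(Oi-Pr)4 (10 mol%), L-(+)-diisopropyl tartrate (15 mol%), t-BuOOH (0.6 equiv), 4 Å molecular sieves, CH2Cl2, −20 °C
Reagents that add atoms: none
Why: Sharpless kinetic resolution: with the L-(+)-tartrate the (S)-enantiomer of an (E)-configured secondary allylic alcohol is epoxidised much faster, so the (R)-alcohol should be recovered, and the electron-rich trisubstituted alkene makes the rate difference large.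

Step 3
Reactants: 4 (2R,3E)-6-(tert-butyldimethylsilyloxy)-4-methylhex-3-en-2-ol
Product: 5 (3R,4E)-3-[2-(tert-butyldimethylsilyloxy)ethyl]-N,N,3-trimethylhex-4-enamide
Conditions: CH3C(OMe)2NMe2 (5 equiv), xylenes, 140 °C
Reagents that add atoms: N,N-dimethylacetamide dimethyl acetal CC(OC)(OC)N(C)C
Why: Eschenmoser–Claisen rearrangement through a chair transition state with the carbinol CH3 pseudo-equatorial forms the C9–C11 bond on the alkene face that carried oxygen, so the carbinol configuration is transferred to the new quaternary C9 and an (E)-propenyl group results.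

Step 4
Reactants: 6 3-bromofuran-2-carbaldehyde
Product: 7 3-bromo-2-ethenylfuran
Conditions: Ph3PCH3Br, KOt-Bu, THF, 0 °C to rt
Reagents that add atoms: methyltriphenylphosphonium bromide C[P+](c1ccccc1)(c1ccccc1)c1ccccc1.[Br-]
Why: Wittig methylenation of the aldehyde leaves the furan and the C–Br bond untouched.

Step 5
Reactants: 7 3-bromo-2-ethenylfuran; 5 (3R,4E)-3-[2-(tert-butyldimethylsilyloxy)ethyl]-N,N,3-trimethylhex-4-enamide
Product: 9 (3R,4E)-3-[2-(tert-butyldimethylsilyloxy)ethyl]-1-(2-ethenylfuran-3-yl)-3-methylhex-4-en-1-one, via furyllithium 8 (not isolated)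
Conditions: 7, n-BuLi, Et2O, −78 °C; then 5, −78 to −40 °C; aq. NH4Cl
Reagents that add atoms: none
Why: Bromine–lithium exchange at −78 °C gives the 3-furyllithium without migration, and its addition to the tertiary amide stops at the tetrahedral intermediate, so the C12 ketone is released only on work-up and over-addition is avoided.

Step 6
Reactants: 9 (3R,4E)-3-[2-(tert-butyldimethylsilyloxy)ethyl]-1-(2-ethenylfuran-3-yl)-3-methylhex-4-en-1-one
Product: 10 (6R)-6-[2-(tert-butyldimethylsilyloxy)ethyl]-6-methyl-5,6-dihydro-4H-cyclohepta[b]furan-4-one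
Conditions: second-generation Grubbs catalyst (5 mol%), CH2Cl2 (0.005 M), 40 °C
Reagents that add atoms: none
Why: Ring-closing metathesis between the vinylfuran and the propenyl group closes ring C with its necessarily cis C1=C10 alkene and releases propene; the quaternary C9 favours closure.

Step 7
Reactants: 10 (6R)-6-[2-(tert-butyldimethylsilyloxy)ethyl]-6-methyl-5,6-dihydro-4H-cyclohepta[b]furan-4-one
Product: 11 (6R)-6-(2-hydroxyethyl)-6-methyl-5,6-dihydro-4H-cyclohepta[b]furan-4-one
Conditions: HF·pyridine, pyridine, THF, 0 °C to rt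
Reagents that add atoms: none
Why: Buffered fluoride cleaves the primary silyl ether and leaves the furyl ketone and the ring alkene alone.

Step 8
Reactants: 11 (6R)-6-(2-hydroxyethyl)-6-methyl-5,6-dihydro-4H-cyclohepta[b]furan-4-one
Product: 12 2-[(6R)-6-methyl-4-oxo-5,6-dihydro-4H-cyclohepta[b]furan-6-yl]acetaldehyde
Conditions: Dess–Martin periodinane, NaHCO3, CH2Cl2, 0 °C to rt
Reagents that add atoms: none
Why: Dess–Martin oxidation of the primary alcohol to the aldehyde under neutral conditions; the product cannot cyclise onto the ketone through a reasonable ring size.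

Step 9
Reactants: 12 2-[(6R)-6-methyl-4-oxo-5,6-dihydro-4H-cyclohepta[b]furan-6-yl]acetaldehyde
Product: 13 2-[(6R)-6-methyl-4-oxo-5,6-dihydro-4H-cyclohepta[b]furan-6-yl]prop-2-enal
Conditions: 37% aq. CH2O, pyrrolidine (20 mol%), propionic acid (20 mol%), i-PrOH, 45 °C
Reagents that add atoms: formaldehyde C=O
Why: Amine-catalysed Mannich-type α-methylenation (the enamine of the aldehyde adds to the formaldehyde iminium, then the amine is eliminated) acts only on the aldehyde, because the aryl ketone forms no enamine under these conditions, and installs C17.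

Step 10
Reactants: 14 1,3-dichloropropan-2-one
Product: 15 [(3-chloroprop-1-en-2-yl)oxy]trimethylsilane
Conditions: Zn, Me3SiCl, THF, 0 °C to rt; distillation
Reagents that add atoms: chlorotrimethylsilane C[Si](C)(C)Cl
Why: Reductive silylation: zinc inserts into one C–Cl bond and the zinc enolate is trapped on oxygen, which gives the enol silane regiospecifically on the dechlorinated side.

Step 11
Reactants: 13 2-[(6R)-6-methyl-4-oxo-5,6-dihydro-4H-cyclohepta[b]furan-6-yl]prop-2-enal; 15 [(3-chloroprop-1-en-2-yl)oxy]trimethylsilane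
Product: 16 (6R)-6-[(3S)-6-chloro-3-hydroxy-5-oxohex-1-en-2-yl]-6-methyl-5,6-dihydro-4H-cyclohepta[b]furan-4-one
Conditions: SiCl4 (1.5 equiv), chiral binaphthyldiamine-derived bisphosphoramide (5 mol%), i-Pr2NEt (10 mol%), CH2Cl2, −78 °C; sat. aq. NaHCO3
Reagents that add atoms: none
Why: Enantioselective Mukaiyama aldol in which the phosphoramide-bound chlorosilyl cation activates only the aldehyde; the catalyst rather than the remote C9 centre should choose the face of the enal and set C7, and the regiodefined enol silane brings C6, C5 and the C19 chloride.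

Step 12
Reactants: 16 (6R)-6-[(3S)-6-chloro-3-hydroxy-5-oxohex-1-en-2-yl]-6-methyl-5,6-dihydro-4H-cyclohepta[b]furan-4-one
Product: 17 (6R)-6-[(3S)-3-(tert-butyldimethylsilyloxy)-6-chloro-5-oxohex-1-en-2-yl]-6-methyl-5,6-dihydro-4H-cyclohepta[b]furan-4-one
Conditions: t-BuMe2SiOTf, 2,6-lutidine, CH2Cl2, −78 °C
Reagents that add atoms: tert-butyldimethylsilyl trifluoromethanesulfonate CC(C)(C)[Si](C)(C)OS(=O)(=O)C(F)(F)F
Why: Silylation blocks retro-aldol cleavage and attack of O7 on the chloromethyl group; a silyl ether is used because a β-acyloxy ketone would eliminate in the basic steps that follow.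

Step 13
Reactants: 17 (6R)-6-[(3S)-3-(tert-butyldimethylsilyloxy)-6-chloro-5-oxohex-1-en-2-yl]-6-methyl-5,6-dihydro-4H-cyclohepta[b]furan-4-one; 18 but-3-enoic acid
Product: 19 (4S)-4-(tert-butyldimethylsilyloxy)-5-[(6R)-6-methyl-4-oxo-5,6-dihydro-4H-cyclohepta[b]furan-6-yl]-2-oxohex-5-en-1-yl but-3-enoate
Conditions: Et3N, NaI (cat.), DMF, rt
Reagents that add atoms: none
Why: SN2 displacement of the activated α-keto chloride by the carboxylate forms the O–C19 bond; the weak base should leave the β-silyloxy ketone and the but-3-enoate unisomerised.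

Step 14
Reactants: 19 (4S)-4-(tert-butyldimethylsilyloxy)-5-[(6R)-6-methyl-4-oxo-5,6-dihydro-4H-cyclohepta[b]furan-6-yl]-2-oxohex-5-en-1-yl but-3-enoate
Product: 21 7-O-tert-butyldimethylsilyl pentacyclic lactone (1R,5S,7S,9R,10S), via vinylbutenolide 20 (not isolated)
Conditions: DBU (1.2 equiv), MeCN, 0 °C to rt; AcOH (1.5 equiv); dilution with PhMe (0.005 M), BHT, 130 °C, sealed tube
Reagents that add atoms: none
Why: DBU removes the doubly activated ester α-proton of 19 and the enolate closes lactone E by 5-exo-trig aldol addition to the C5 ketone followed by E1cB loss of water (the known α-acyloxy ketone to butenolide condensation), giving 3-vinylbutenolide 20, a 2-carbonyl diene C2=C3–C4=C5. On heating, 20 should undergo a concerted, asynchronous type-1 intramolecular Diels–Alder reaction of a 1,3,9-decatriene (closest precedent: thermal cycloadditions of decatrienes that carry the tether on a (Z)-locked diene terminus), in which bonds C5–C10 and C2–C1 form together, so ring A arises as the [4+2] cyclohexene and ring B as the six-membered ring that the C6–C9 tether closes through the new C5–C10 bond. Because lactone E holds C6 in the inside (Z) position of the diene terminus, only the transition state with C9 exo can span the tether, which makes the A/B fusion cis and places C19 syn to H10 (C5 and C10 set by geometry). Suprafacial addition to the cis ring alkene C1=C10 makes H1 syn to H10 (C1), and the tether anchored at quaternary C9 can reach only the alkene face syn to C8 and anti to the C9 methyl, so C9 fixes the absolute sense and the B/C fusion is cis; the C7 silyloxy group sits pseudo-equatorial in the chair-like tether. The step needs periselectivity (tethered [4+2] over diene dimerisation, over a [1,5]-hydrogen shift of the (Z)-substituted diene and over the vinylfuran acting as a diene), and this should be secured by the six-membered tether ring, the gem-disubstitution at C9, high dilution, a radical inhibitor and neutralisation of the base before heating.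

Step 15
Reactants: 21 7-O-tert-butyldimethylsilyl pentacyclic lactone
Product: 22 7-hydroxy pentacyclic lactone (1R,5S,7S,9R,10S)
Conditions: HF·pyridine, THF, 0 °C to rt
Reagents that add atoms: none
Why: Acidic fluoride removes the secondary silyl ether without opening the lactone or epimerising C1, which a basic fluoride source could do.

Step 16
Reactants: 22 7-hydroxy pentacyclic lactone
Product: 23 CNP0273675.2
Conditions: Ac2O, DMAP (cat.), pyridine, CH2Cl2, 0 °C to rt
Reagents that add atoms: acetic anhydride CC(=O)OC(C)=O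
Why: DMAP-catalysed acetylation of the secondary allylic alcohol proceeds with retention at C7 and touches no other group.

**Compound list**

1 | tert-butyl(but-3-yn-1-yloxy)dimethylsilane | C#CCCO[Si](C)(C)C(C)(C)C | starting material
2 | (E)-[4-(tert-butyldimethylsilyloxy)-2-methylbut-1-en-1-yl]dimethylalane (not isolated) | C/C(CCO[Si](C)(C)C(C)(C)C)=C\[Al](C)C | intermediate
3 | rac-(E)-6-(tert-butyldimethylsilyloxy)-4-methylhex-3-en-2-ol | C/C(CCO[Si](C)(C)C(C)(C)C)=C\C(C)O | intermediate
4 | (2R,3E)-6-(tert-butyldimethylsilyloxy)-4-methylhex-3-en-2-ol | C/C(CCO[Si](C)(C)C(C)(C)C)=C\[C@@H](C)O | intermediate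
5 | (3R,4E)-3-[2-(tert-butyldimethylsilyloxy)ethyl]-N,N,3-trimethylhex-4-enamide | CN(C)C(=O)C[C@](CCO[Si](C)(C)C(C)(C)C)(C)/C=C/C | intermediate
6 | 3-bromofuran-2-carbaldehyde | O=Cc1occc1Br | starting material
7 | 3-bromo-2-ethenylfuran | C=Cc1occc1Br | intermediate
8 | (2-ethenylfuran-3-yl)lithium (not isolated) | [Li]c1ccoc1C=C | intermediate
9 | (3R,4E)-3-[2-(tert-butyldimethylsilyloxy)ethyl]-1-(2-ethenylfuran-3-yl)-3-methylhex-4-en-1-one | C=Cc1occc1C(=O)C[C@](CCO[Si](C)(C)C(C)(C)C)(C)/C=C/C | intermediate
10 | (6R)-6-[2-(tert-butyldimethylsilyloxy)ethyl]-6-methyl-5,6-dihydro-4H-cyclohepta[b]furan-4-one | CC(C)(C)[Si](C)(C)OCC[C@]1(C)CC(=O)c2ccoc2C=C1 | intermediate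
11 | (6R)-6-(2-hydroxyethyl)-6-methyl-5,6-dihydro-4H-cyclohepta[b]furan-4-one | OCC[C@]1(C)CC(=O)c2ccoc2C=C1 | intermediate
12 | 2-[(6R)-6-methyl-4-oxo-5,6-dihydro-4H-cyclohepta[b]furan-6-yl]acetaldehyde | O=CC[C@]1(C)CC(=O)c2ccoc2C=C1 | intermediate
13 | 2-[(6R)-6-methyl-4-oxo-5,6-dihydro-4H-cyclohepta[b]furan-6-yl]prop-2-enal | O=CC(=C)[C@]1(C)CC(=O)c2ccoc2C=C1 | intermediate
14 | 1,3-dichloropropan-2-one | O=C(CCl)CCl | starting material
15 | [(3-chloroprop-1-en-2-yl)oxy]trimethylsilane | C=C(CCl)O[Si](C)(C)C | intermediate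
16 | (6R)-6-[(3S)-6-chloro-3-hydroxy-5-oxohex-1-en-2-yl]-6-methyl-5,6-dihydro-4H-cyclohepta[b]furan-4-one | ClCC(=O)C[C@H](O)C(=C)[C@]1(C)CC(=O)c2ccoc2C=C1 | intermediate
17 | (6R)-6-[(3S)-3-(tert-butyldimethylsilyloxy)-6-chloro-5-oxohex-1-en-2-yl]-6-methyl-5,6-dihydro-4H-cyclohepta[b]furan-4-one | ClCC(=O)C[C@H](O[Si](C)(C)C(C)(C)C)C(=C)[C@]1(C)CC(=O)c2ccoc2C=C1 | intermediate
18 | but-3-enoic acid | C=CCC(=O)O | starting material
19 | (4S)-4-(tert-butyldimethylsilyloxy)-5-[(6R)-6-methyl-4-oxo-5,6-dihydro-4H-cyclohepta[b]furan-6-yl]-2-oxohex-5-en-1-yl but-3-enoate | C=CCC(=O)OCC(=O)C[C@H](O[Si](C)(C)C(C)(C)C)C(=C)[C@]1(C)CC(=O)c2ccoc2C=C1 | intermediate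
20 | 4-{(2S)-2-(tert-butyldimethylsilyloxy)-3-[(6R)-6-methyl-4-oxo-5,6-dihydro-4H-cyclohepta[b]furan-6-yl]but-3-en-1-yl}-3-ethenylfuran-2(5H)-one (not isolated) | C=CC1=C(C[C@H](O[Si](C)(C)C(C)(C)C)C(=C)[C@]2(C)CC(=O)c3ccoc3C=C2)COC1=O | intermediate
21 | pentacyclic lactone with OSi(t-Bu)Me2 at C7, target skeleton, (1R,5S,7S,9R,10S) in the numbering of the plan | C=C1[C@@H](O[Si](C)(C)C(C)(C)C)C[C@@]23COC(=O)C2=CC[C@H]2c4occc4C(=O)C[C@]1(C)[C@H]23 | intermediate
22 | pentacyclic lactone with OH at C7, (1R,5S,7S,9R,10S) | C=C1[C@@H](O)C[C@@]23COC(=O)C2=CC[C@H]2c4occc4C(=O)C[C@]1(C)[C@H]23 | intermediate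
23 | CNP0273675.2, the 7-acetate, (1R,5S,7S,9R,10S) | C=C1[C@@H](OC(C)=O)C[C@@]23COC(=O)C2=CC[C@H]2c4occc4C(=O)C[C@]1(C)[C@H]23 | target

**Step count**

Total: 16 steps. Longest linear sequence: 14 steps (steps 1–3, 5–9, 11–16); steps 4 and 10 are side branches.

**Steps most likely to fail**

Step 14. The vinyl diene may isomerise or oligomerise while base is still present, or the cycloaddition may be too slow against the [1,5]-hydrogen shift of the (Z)-substituted diene. The fallback sets out from 17 and returns at 21. Compound 17 would be esterified with lithium acetoacetate (NaI, DMF) to the 3-oxobutanoate F1. Et3N would then effect the much easier intramolecular Knoevenagel condensation to the 3-acetylbutenolide F2. Et3SiOTf and Et3N at −78 °C should give the 2-silyloxy diene F3, an electron-rich diene that should cyclise on milder heating through the same tether-controlled transition state to the silyl enol ether F4. CsF and PhNTf2 would convert this into the enol triflate F5, and Pd(OAc)2, PPh3, Bu3N and HCO2H would reduce the triflate to the C3–H alkene, which is 21.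

Step 11. The chloro enol silane may react sluggishly with the hindered enal, or the catalyst may give poor facial control next to the quaternary centre. The fallback sets out from 13 and returns at 19. Compound 13 would be treated with the diisopinocampheylboron enolate of 1-(triethylsilyloxy)propan-2-one (Ipc2BCl, Et3N, antipode chosen for the (S)-carbinol, oxidative work-up) to give the β-hydroxy ketone F6. t-BuMe2SiOTf and 2,6-lutidine would give the bis-silyl ether F7, and PPTS in MeOH should remove the primary triethylsilyl group selectively to leave the α-hydroxy ketone F8. Esterification with 18 (EDC, DMAP, 0 °C) would give 19.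

Step 3. At 140 °C the allylic alcohol may eliminate, or a competing boat transition state may erode the chirality transfer. The fallback sets out from 4 and returns at 9. Compound 4 would be acetylated (Ac2O, DMAP) to the acetate F9. LiN(SiMe3)2 and Me3SiCl at −78 °C followed by warming should give, by Ireland–Claisen rearrangement through the same chair at or below room temperature, the carboxylic acid F10. Its lithium carboxylate (LiH, THF) would be treated with 8 and worked up with acid to give 9.

**Further compounds**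

F1 | step 14 | (4S)-4-(tert-butyldimethylsilyloxy)-5-[(6R)-6-methyl-4-oxo-5,6-dihydro-4H-cyclohepta[b]furan-6-yl]-2-oxohex-5-en-1-yl 3-oxobutanoate | CC(=O)CC(=O)OCC(=O)C[C@H](O[Si](C)(C)C(C)(C)C)C(=C)[C@]1(C)CC(=O)c2ccoc2C=C1
F2 | step 14 | 3-acetyl-4-{(2S)-2-(tert-butyldimethylsilyloxy)-3-[(6R)-6-methyl-4-oxo-5,6-dihydro-4H-cyclohepta[b]furan-6-yl]but-3-en-1-yl}furan-2(5H)-one | CC(=O)C1=C(C[C@H](O[Si](C)(C)C(C)(C)C)C(=C)[C@]2(C)CC(=O)c3ccoc3C=C2)COC1=O
F3 | step 14 | 3-[1-(triethylsilyloxy)ethenyl] analogue of 20 | C=C(O[Si](CC)(CC)CC)C1=C(C[C@H](O[Si](C)(C)C(C)(C)C)C(=C)[C@]2(C)CC(=O)c3ccoc3C=C2)COC1=O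
F4 | step 14 | 3-(triethylsilyloxy) derivative of 21 (silyl enol ether) | C=C1[C@@H](O[Si](C)(C)C(C)(C)C)C[C@@]23COC(=O)C2=C(O[Si](CC)(CC)CC)C[C@H]2c4occc4C(=O)C[C@]1(C)[C@H]23
F5 | step 14 | 3-(trifluoromethanesulfonyloxy) derivative of 21 (enol triflate) | C=C1[C@@H](O[Si](C)(C)C(C)(C)C)C[C@@]23COC(=O)C2=C(OS(=O)(=O)C(F)(F)F)C[C@H]2c4occc4C(=O)C[C@]1(C)[C@H]23
F6 | step 11 | (6R)-6-[(3S)-3-hydroxy-5-oxo-6-(triethylsilyloxy)hex-1-en-2-yl]-6-methyl-5,6-dihydro-4H-cyclohepta[b]furan-4-one | CC[Si](CC)(CC)OCC(=O)C[C@H](O)C(=C)[C@]1(C)CC(=O)c2ccoc2C=C1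
F7 | step 11 | (6R)-6-[(3S)-3-(tert-butyldimethylsilyloxy)-5-oxo-6-(triethylsilyloxy)hex-1-en-2-yl]-6-methyl-5,6-dihydro-4H-cyclohepta[b]furan-4-one | CC[Si](CC)(CC)OCC(=O)C[C@H](O[Si](C)(C)C(C)(C)C)C(=C)[C@]1(C)CC(=O)c2ccoc2C=C1
F8 | step 11 | (6R)-6-[(3S)-3-(tert-butyldimethylsilyloxy)-6-hydroxy-5-oxohex-1-en-2-yl]-6-methyl-5,6-dihydro-4H-cyclohepta[b]furan-4-one | OCC(=O)C[C@H](O[Si](C)(C)C(C)(C)C)C(=C)[C@]1(C)CC(=O)c2ccoc2C=C1
F9 | step 3 | (2R,3E)-6-(tert-butyldimethylsilyloxy)-4-methylhex-3-en-2-yl acetate | C/C(CCO[Si](C)(C)C(C)(C)C)=C\[C@@H](C)OC(C)=O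
F10 | step 3 | (3R,4E)-3-[2-(tert-butyldimethylsilyloxy)ethyl]-3-methylhex-4-enoic acid | OC(=O)C[C@](CCO[Si](C)(C)C(C)(C)C)(C)/C=C/C
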